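Labdane numbering is used. Ring A is cut at C1–C10 and C3–C4, so that C1–C3 come from 1-chloro-3-iodopropane and the rest of the bicycle from (S)-carvone, whose stereocentre is C5. The feature exploited is the 1,5-relationship of the C9 ketone of ring B and the C18 ester across C10–C5–C4: both termini are enolisable, so one pot alkylates C10 and then C4, closes ring A and sets the two quaternary centres C10 and C4 as a trans-decalin. The precursor is a monocyclic δ-keto ester. The carvone carbonyl then becomes C9 (methylenation, hydroboration, alkyl–alkyl Suzuki coupling) and its alkene delivers the C8 carbinol.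

Key step: step 5

Remark on numbering: ring A = C1–C5 and C10; ring B = C5–C10; C18 = carboxyl carbon on C4; C19, C20 and C17 = methyls on C4, C10 and C8; C11–C16 = side chain. Centres that are enolised again later (C10 and C4 before step 5) are carried as epimer mixtures.

Assumption: (R)-2-methylbutane-1,4-diol (14) is taken as a purchased chiral-pool diol; it is also the LiAlH4 reduction product of dimethyl (R)-2-methylsuccinate.

Step 1
Reactants: 1 (S)-(+)-carvone; 2 iodomethane
Product: 3 (5S)-2,6-dimethyl-5-(prop-1-en-2-yl)cyclohex-2-en-1-one (mixture of C6 epimers)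
Conditions: LiN(iPr)2, THF, −78 °C; MeI, −78 → 0 °C
Reagents that add atoms: iodomethane CI
Why: Kinetic α′-deprotonation of the cross-conjugated enone and SN2 methylation of the lithium enolate (ketone enolate alkylation) install C20; the new C10 centre forms as an epimer mixture that is erased when C10 is enolised again in step 5.

Step 2
Reactants: 3
Product: 5 (5R)-5-(1-hydroxypropan-2-yl)-2,6-dimethylcyclohex-2-en-1-ol (carvone centre unchanged; mixture at the other centres), via bis(9-BBN) adduct 4 (not isolated)
Conditions: 9-BBN (2.5 equiv), THF, 0 → 23 °C; then NaOH, H2O2, 0 °C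
Reagents that add atoms: hydrogen peroxide OO; 9-borabicyclo[3.3.1]nonane B1C2CCCC1CCC2 (boron stays only in 4)
Why: Hydroboration–oxidation: 9-BBN puts boron on the terminal carbon of the 1,1-disubstituted isopropenyl group and reduces the enone carbonyl 1,2, and alkaline peroxide replaces boron by oxygen so that C18 reaches the alcohol level; the new C4 and carbinol centres are mixtures that converge in steps 3 and 5.

Step 3
Reactants: 5
Product: 6 2-[(1S)-2,4-dimethyl-3-oxocyclohex-4-en-1-yl]propanoic acid (mixture at ring C2 and at the propanoic α-carbon)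
Conditions: CrO3, H2SO4, acetone/H2O, 0 °C
Reagents that add atoms: water O
Why: Jones oxidation returns the allylic alcohol to the enone and takes the primary alcohol through its aldehyde hydrate to the C18 carboxylic acid; no lasting stereocentre is formed.

Step 4
Reactants: 6; 7 benzyl bromide
Product: 8 benzyl 2-[(1S)-2,4-dimethyl-3-oxocyclohex-4-en-1-yl]propanoate (same epimer mixture)
Conditions: K2CO3, DMF, 23 °C
Reagents that add atoms: benzyl bromide BrCc1ccccc1
Why: SN2 O-alkylation of the potassium carboxylate gives a benzyl ester that tolerates the enolate and organoboron steps and can later be removed by hydrogenolysis beside an acetate.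

Step 5
Reactants: 8; 9 1-chloro-3-iodopropane
Product: 11 benzyl (1S,4aR,8aS)-1,4a,6-trimethyl-5-oxo-1,2,3,4,4a,5,8,8a-octahydronaphthalene-1-carboxylate, via chloropropyl ketone 10 (not isolated)
Conditions: one flask: LiN(iPr)2 (1.05 equiv), THF, −78 °C; ClCH2CH2CH2I, DMPU, −78 → −10 °C; then LiN(iPr)2 (1.3 equiv), −78 → 23 °C
Reagents that add atoms: 1-chloro-3-iodopropane ClCCCI
Why: LiN(iPr)2 first removes the ketone α′ proton at C10 (more acidic than the ester α proton), and the enolate is alkylated by the iodide end of the reagent anti to the pseudoaxial C5 substituent, as in sequential alkylations of carvone, to give chloride 10; the second charge of base forms the C4 ester enolate, which displaces chloride at C3. The closest known reaction types are the α′-alkylation of carvone enolates and the annulation of bis-enolates with 1,3-dihalopropanes. Ring A closes in a 6-(enolexo)-exo-tet mode through a chair in which C10–C1 and C5–C4 are both equatorial on ring B, so the decalin is trans-fused. C10 is controlled by the carvone stereocentre C5 (C1 enters trans to it), and C4 by allylic 1,3-strain: the ester enolate keeps C5–H in its plane and is attacked by the tethered C3 from the C10 side, which should place the ester equatorial and the C4 methyl axial, syn to the C10 methyl. The step needs the order C10 before C4 and iodide before chloride; the first is secured by the acidity gap between ketone and ester, the second by the mixed dihalide, and the C7=C8 bond blocks enolisation toward C8.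

Step 6
Reactants: 11; 12 methyltriphenylphosphonium bromide
Product: 13 benzyl (1S,4aR,8aS)-1,4a,6-trimethyl-5-methylidene-1,2,3,4,4a,5,8,8a-octahydronaphthalene-1-carboxylate
Conditions: Ph3PCH3Br, KOtBu, toluene, 23 → 90 °C
Reagents that add atoms: methyltriphenylphosphonium bromide C[P+](c1ccccc1)(c1ccccc1)c1ccccc1.[Br-]
Why: Wittig methylenation of the hindered ketone, which cannot enolise toward C10, installs C11 as an exocyclic methylene; no stereocentre is formed.

Step 7
Reactants: 14 (R)-2-methylbutane-1,4-diol; 15 vinyl acetate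
Product: 16 (R)-4-hydroxy-3-methylbutyl acetate
Conditions: Candida antarctica lipase B (immobilised), vinyl acetate, MTBE, 23 °C
Reagents that add atoms: vinyl acetate CC(=O)OC=C
Why: Lipase-catalysed irreversible transesterification (acyl transfer from the enol ester) should acylate the unbranched primary hydroxyl in preference to the β-branched one; the stereocentre is not involved.

Step 8
Reactants: 16
Product: 17 (R)-4-bromo-3-methylbutyl acetate
Conditions: CBr4, PPh3, CH2Cl2, 0 °C
Reagents that add atoms: tetrabromomethane BrC(Br)(Br)Br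
Why: Appel bromination converts the remaining primary alcohol into the bromide by SN2 at CH2; the adjacent stereocentre (C13) is untouched.

Step 9
Reactants: 13; 17
Product: 19 benzyl (1S,4aS,5R,8aS)-5-[(3S)-5-acetoxy-3-methylpentyl]-1,4a,6-trimethyl-1,2,3,4,4a,5,8,8a-octahydronaphthalene-1-carboxylate, via C11 alkylborane 18 (not isolated)
Conditions: 9-BBN, THF, 23 → 60 °C; then 17, Pd(OAc)2 (cat.), PCy3, K3PO4·H2O, THF, 23 °C
Reagents that add atoms: (R)-4-bromo-3-methylbutyl acetate CC(=O)OCC[C@@H](C)CBr; 9-borabicyclo[3.3.1]nonane B1C2CCCC1CCC2 (boron stays only in 18)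
Why: Hydroboration of the less hindered exocyclic alkene puts boron on C11 and hydrogen on C9 from the face anti to the axial C10 methyl, which should set C9 with the side chain equatorial, and the B-alkyl Suzuki–Miyaura coupling with the primary bromide (trialkylphosphine palladium catalyst) then forms C11–C12 without touching C13.

Step 10
Reactants: 19
Product: 21 benzyl (1S,4aR,5S,6S,8aS)-5-[(3S)-5-acetoxy-3-methylpentyl]-6-hydroxy-1,4a,6-trimethyldecahydronaphthalene-1-carboxylate, via C8 hydroperoxide 20 (not isolated)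
Conditions: Co(acac)2 (cat.), PhSiH3, O2 (1 atm), THF, 23 °C; then PPh3
Reagents that add atoms: dioxygen O=O
Why: Mukaiyama hydration (hydrogen-atom transfer from a cobalt hydride to C7, capture of the tertiary C8 radical by O2, reduction of the hydroperoxide) is Markovnikov, and O2 should approach C8 equatorially, anti to the 1,3-related axial C10 methyl, which gives the C8 carbinol with its methyl axial.

Step 11
Reactants: 21
Product: 22 (1S,4aR,5S,6S,8aS)-5-[(3S)-5-acetoxy-3-methylpentyl]-6-hydroxy-1,4a,6-trimethyldecahydronaphthalene-1-carboxylic acid (target)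
Conditions: H2 (1 atm), Pd/C, EtOAc, 23 °C
Reagents that add atoms: none
Why: Hydrogenolysis of the benzyl ester over palladium frees the C18 acid; the acetate, the tertiary alcohol and all stereocentres are inert.

Compound list

1 | (S)-(+)-carvone, (5S)-2-methyl-5-(prop-1-en-2-yl)cyclohex-2-en-1-one | CC1=CC[C@H](C(C)=C)CC1=O | starting material
2 | iodomethane | CI | starting material
3 | (5S)-2,6-dimethyl-5-(prop-1-en-2-yl)cyclohex-2-en-1-one, C6 epimers | CC1=CC[C@H](C(C)=C)C(C)C1=O | intermediate
4 | bis(9-BBN) adduct of 3: carbonyl reduced to its O-(9-borabicyclo[3.3.1]nonan-9-yl) ether, isopropenyl hydroborated at the terminal carbon | CC1=CC[C@H](C(C)CB2C3CCCC2CCC3)C(C)C1OB1C2CCCC1CCC2 | intermediate (not isolated)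
5 | (5R)-5-(1-hydroxypropan-2-yl)-2,6-dimethylcyclohex-2-en-1-ol, diastereomer mixture | CC1=CC[C@H](C(C)CO)C(C)C1O | intermediate
6 | 2-[(1S)-2,4-dimethyl-3-oxocyclohex-4-en-1-yl]propanoic acid, epimer mixture | CC1=CC[C@H](C(C)C(=O)O)C(C)C1=O | intermediate
7 | benzyl bromide | BrCc1ccccc1 | starting material
8 | benzyl 2-[(1S)-2,4-dimethyl-3-oxocyclohex-4-en-1-yl]propanoate, epimer mixture | CC1=CC[C@H](C(C)C(=O)OCc2ccccc2)C(C)C1=O | intermediate
9 | 1-chloro-3-iodopropane | ClCCCI | starting material
10 | benzyl 2-[(1R,2R)-2-(3-chloropropyl)-2,4-dimethyl-3-oxocyclohex-4-en-1-yl]propanoate, epimers at the propanoate α-carbon | O=C1[C@](C)(CCCCl)[C@@H](C(C)C(=O)OCc2ccccc2)CC=C1C | intermediate (not isolated)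
11 | benzyl (1S,4aR,8aS)-1,4a,6-trimethyl-5-oxo-1,2,3,4,4a,5,8,8a-octahydronaphthalene-1-carboxylate (trans-decalin; C4 methyl syn to C10 methyl) | O=C1[C@]2(C)CCC[C@](C)(C(=O)OCc3ccccc3)[C@H]2CC=C1C | intermediate
12 | methyltriphenylphosphonium bromide | C[P+](c1ccccc1)(c1ccccc1)c1ccccc1.[Br-] | starting material
13 | benzyl (1S,4aR,8aS)-1,4a,6-trimethyl-5-methylidene-1,2,3,4,4a,5,8,8a-octahydronaphthalene-1-carboxylate | C=C1[C@]2(C)CCC[C@](C)(C(=O)OCc3ccccc3)[C@H]2CC=C1C | intermediate
14 | (R)-2-methylbutane-1,4-diol | OCC[C@@H](C)CO | starting material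
15 | vinyl acetate | CC(=O)OC=C | starting material
16 | (R)-4-hydroxy-3-methylbutyl acetate | CC(=O)OCC[C@@H](C)CO | intermediate
17 | (R)-4-bromo-3-methylbutyl acetate | CC(=O)OCC[C@@H](C)CBr | intermediate
18 | benzyl (1S,4aS,5R,8aS)-5-[(9-borabicyclo[3.3.1]nonan-9-yl)methyl]-1,4a,6-trimethyl-1,2,3,4,4a,5,8,8a-octahydronaphthalene-1-carboxylate | C(B1C2CCCC1CCC2)[C@H]1[C@]2(C)CCC[C@](C)(C(=O)OCc3ccccc3)[C@H]2CC=C1C | intermediate (not isolated)
19 | benzyl (1S,4aS,5R,8aS)-5-[(3S)-5-acetoxy-3-methylpentyl]-1,4a,6-trimethyl-1,2,3,4,4a,5,8,8a-octahydronaphthalene-1-carboxylate | CC(=O)OCC[C@@H](C)CC[C@H]1[C@]2(C)CCC[C@](C)(C(=O)OCc3ccccc3)[C@H]2CC=C1C | intermediate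
20 | benzyl (1S,4aR,5S,6S,8aS)-5-[(3S)-5-acetoxy-3-methylpentyl]-6-hydroperoxy-1,4a,6-trimethyldecahydronaphthalene-1-carboxylate | CC(=O)OCC[C@@H](C)CC[C@H]1[C@]2(C)CCC[C@](C)(C(=O)OCc3ccccc3)[C@H]2CC[C@]1(C)OO | intermediate (not isolated)
21 | benzyl (1S,4aR,5S,6S,8aS)-5-[(3S)-5-acetoxy-3-methylpentyl]-6-hydroxy-1,4a,6-trimethyldecahydronaphthalene-1-carboxylate | CC(=O)OCC[C@@H](C)CC[C@H]1[C@]2(C)CCC[C@](C)(C(=O)OCc3ccccc3)[C@H]2CC[C@]1(C)O | intermediate
22 | (1S,4aR,5S,6S,8aS)-5-[(3S)-5-acetoxy-3-methylpentyl]-6-hydroxy-1,4a,6-trimethyldecahydronaphthalene-1-carboxylic acid | CC(=O)OCC[C@@H](C)CC[C@H]1[C@]2(C)CCC[C@](C)(C(=O)O)[C@H]2CC[C@]1(C)O | target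

Total step count: 11. Longest linear sequence: 9 steps (steps 1–6 and 9–11, from (S)-carvone); steps 7 and 8 make the side-chain fragment.

Steps most likely to fail

Step 5. In the second stage, proton transfer from C6 to the ester enolate (or direct γ-deprotonation of the enone) can give the dienolate, which may close on oxygen or on C8 while the slow chloride displacement is pending. A weak preference of the enolate for the conformer with C5–H in its plane would also erode the facial selectivity at C4. The fallback makes the two bonds in separate steps with a differentiated three-carbon unit, so that the ring closure runs on a purified iodide at −78 °C, faster than any equilibration with the dienolate. It sets out from 8: alkylation at C10 with tert-butyl(3-iodopropoxy)dimethylsilane (LiN(iPr)2, THF/DMPU) should give benzyl 2-[(1R,2R)-2-[3-(tert-butyldimethylsilyloxy)propyl]-2,4-dimethyl-3-oxocyclohex-4-en-1-yl]propanoate F1. Bu4NF buffered with AcOH frees the primary alcohol F2, and I2, PPh3 and imidazole convert it into the primary iodide F3. LiN(iPr)2 in THF at −78 °C then closes ring A and the route is rejoined at 11.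

Step 9. Both coupling partners are β-branched, so oxidative addition and transmetalation may be slow enough for protodeboronation and β-hydride elimination to take over. The fallback forms C11–C12 by olefination. It sets out from 13: hydroboration as before and oxidation of borane 18 with NaBO3 give the primary alcohol F4, and Dess–Martin periodinane gives the aldehyde F5, whose formyl group is already equatorial. Bromide 17 and PPh3 (MeCN, 80 °C) give the phosphonium salt F6, which NaN(SiMe3)2 at −78 °C converts into the ylide F7. Wittig reaction of F7 with F5 should give the Z-alkene F8. Diimide (TsNHNH2, NaOAc) reduces the disubstituted alkene in preference to the trisubstituted ring alkene, and the route is rejoined at 19.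

Step 10. Capture of the planar C8 radical by O2 may show poor facial selectivity, and the radical may be reduced to the alkane instead. The fallback delivers the C8 oxygen by a concerted syn addition anti to the C10 methyl and removes the extra C7 oxygen with hydride. It sets out from 19: OsO4 (cat.) with N-methylmorpholine N-oxide should give the 7,8-cis-diol F9 (benzyl (1S,4aR,5S,6R,7S,8aS)-5-[(3S)-5-acetoxy-3-methylpentyl]-6,7-dihydroxy-1,4a,6-trimethyldecahydronaphthalene-1-carboxylate). SOCl2 and Et3N give the cyclic sulfite F10, and RuCl3 (cat.) with NaIO4 oxidises it to the cyclic sulfate F11. NaBH4 in N,N-dimethylacetamide opens F11 at the secondary C7 to the C8 sulfate monoester F12, and aqueous H2SO4 in THF hydrolyses it, so that the route is rejoined at 21.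

Further compounds

F1 | step 5 | benzyl 2-[(1R,2R)-2-[3-(tert-butyldimethylsilyloxy)propyl]-2,4-dimethyl-3-oxocyclohex-4-en-1-yl]propanoate | O=C1[C@](C)(CCCO[Si](C)(C)C(C)(C)C)[C@@H](C(C)C(=O)OCc2ccccc2)CC=C1C
F2 | step 5 | benzyl 2-[(1R,2R)-2-(3-hydroxypropyl)-2,4-dimethyl-3-oxocyclohex-4-en-1-yl]propanoate | O=C1[C@](C)(CCCO)[C@@H](C(C)C(=O)OCc2ccccc2)CC=C1C
F3 | step 5 | benzyl 2-[(1R,2R)-2-(3-iodopropyl)-2,4-dimethyl-3-oxocyclohex-4-en-1-yl]propanoate | O=C1[C@](C)(CCCI)[C@@H](C(C)C(=O)OCc2ccccc2)CC=C1C
F4 | step 9 | benzyl (1S,4aR,5R,8aS)-5-(hydroxymethyl)-1,4a,6-trimethyl-1,2,3,4,4a,5,8,8a-octahydronaphthalene-1-carboxylate | OC[C@H]1[C@]2(C)CCC[C@](C)(C(=O)OCc3ccccc3)[C@H]2CC=C1C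
F5 | step 9 | benzyl (1S,4aR,5R,8aS)-5-formyl-1,4a,6-trimethyl-1,2,3,4,4a,5,8,8a-octahydronaphthalene-1-carboxylate | O=C[C@H]1[C@]2(C)CCC[C@](C)(C(=O)OCc3ccccc3)[C@H]2CC=C1C
F6 | step 9 | [(2R)-4-acetoxy-2-methylbutyl]triphenylphosphonium bromide | CC(=O)OCC[C@@H](C)C[P+](c1ccccc1)(c1ccccc1)c1ccccc1.[Br-]
F7 | step 9 | [(2R)-4-acetoxy-2-methylbutylidene]triphenylphosphorane | CC(=O)OCC[C@@H](C)C=P(c1ccccc1)(c1ccccc1)c1ccccc1
F8 | step 9 | benzyl (1S,4aR,5R,8aS)-5-[(1Z,3R)-5-acetoxy-3-methylpent-1-en-1-yl]-1,4a,6-trimethyl-1,2,3,4,4a,5,8,8a-octahydronaphthalene-1-carboxylate | CC(=O)OCC[C@@H](C)/C=C\[C@H]1[C@]2(C)CCC[C@](C)(C(=O)OCc3ccccc3)[C@H]2CC=C1C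
F9 | step 10 | benzyl (1S,4aR,5S,6R,7S,8aS)-5-[(3S)-5-acetoxy-3-methylpentyl]-6,7-dihydroxy-1,4a,6-trimethyldecahydronaphthalene-1-carboxylate | CC(=O)OCC[C@@H](C)CC[C@H]1[C@]2(C)CCC[C@](C)(C(=O)OCc3ccccc3)[C@H]2C[C@H](O)[C@]1(C)O
F10 | step 10 | 7,8-cyclic sulfite of F9 (mixture at sulfur) | CC(=O)OCC[C@@H](C)CC[C@H]1[C@]2(C)CCC[C@](C)(C(=O)OCc3ccccc3)[C@H]2C[C@@H]4OS(=O)O[C@]14C
F11 | step 10 | 7,8-cyclic sulfate of F9 | CC(=O)OCC[C@@H](C)CC[C@H]1[C@]2(C)CCC[C@](C)(C(=O)OCc3ccccc3)[C@H]2C[C@@H]4OS(=O)(=O)O[C@]14C
F12 | step 10 | sodium salt of the C8 sulfate monoester of 21 | CC(=O)OCC[C@@H](C)CC[C@H]1[C@]2(C)CCC[C@](C)(C(=O)OCc3ccccc3)[C@H]2CC[C@]1(C)OS(=O)(=O)[O-].[Na+]
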